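## Structural features

Triphloroethol A (C18H14O9) consists of three benzene rings linked in a row by two diaryl ether oxygens, with seven free phenolic hydroxyls and no other functional group. There is no stereocenter, so no stereocenters stand next to each other and no stereochemical control is needed. Ring A is a 3,5-dihydroxyphenyl group and ring C is a 2,4,6-trihydroxyphenyl group whose ether oxygen lies between two hydroxyls. Ring B is numbered so that C1 carries the oxygen to ring A, C2 and C4 carry hydroxyls, C3 and C5 carry hydrogen and C6 carries the oxygen to ring C. The ether carbons C1 and C6 are neighbours, and C1 is flanked on both sides by oxygen-bearing carbons. All three rings are phloroglucinol-like, so the free phenols are easily oxidized as phenolates, are attacked by electrophiles such as halogenating agents and carbocations, and make the heptaphenol polar and hard to purify. The real difficulty is the pair of adjacent, doubly ortho-substituted diaryl ether bonds, which an aryl–oxygen coupling would have to form between hindered, electron-rich partners. The key step sidesteps this by building ring B between the two ether oxygens: C1 to C4 of ring B, with the ring-A oxygen on C1 and oxygen on C2 and C4, correspond to the dienol ether of a 4-aryloxy acetoacetate, and C5–C6 correspond to an alkyne that carries the ring-C oxygen on C6 and a removable carboxyl on C5.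

## Logic of the disconnections

**17 to 16.** Five O–CH3 bonds on rings A and C are added. Methyl ethers are the smallest groups that fit beside the congested ring-C oxygen, they come with the purchasable phenols, and they survive alkyllithium, amide base, heat and acid. The gain is that every earlier intermediate is a neutral ether that can be chromatographed. The forward step must cleave five aryl methyl ethers without breaking either diaryl ether, and the heptaphenol must be isolated without oxidation.

**16 to 14 (through 15).** A carboxyl group is added at C5 of ring B, as its tert-butyl ester. C5 is hydrogen in the target and is the one position where an acceptor can be placed and later removed, because it is ortho to the C4 hydroxyl and the C6 aryloxy group and para to the C2 hydroxyl. The tert-butyl group is chosen so that the ester is opened by acid at the alkyl–oxygen bond and not by hydroxide at a carbonyl flanked by two ortho substituents in an air-sensitive phenolate. This shortens the end of the route to two steps. The forward step must intercept the tert-butyl cation before it alkylates an electron-rich ring, and the decarboxylation must go to completion.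

**14 to 5 and 12.** The bonds C1–C6 and C4–C5 of ring B are cut. This removes ring B and leaves each diaryl ether oxygen on an open-chain carbon, so the problem falls into two pieces of similar size, each derived from one purchasable phenol. The forward step needs a single orientation of diene and alkyne, and the diene must react with a donor-substituted, hindered alkynoate.

**12 to 8 and 9 (through 11 and 10).** The bond between the alkyne carbon and the ester carbon is cut. This separates the carboxyl carbon from a two-carbon aryloxy unit that can be carried as a stable dichlorovinyl ether. The forward step must generate the acetylide without metalating ring C between its methoxy groups, and the ynol ether must not be hydrated on isolation.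

**8 to 6 and 7.** The bond between the ring-C oxygen and the two-carbon unit is cut. The hindered ring-C ether is thus made by adding a phenoxide to a linear two-carbon electrophile, where the two ortho substituents matter least. The forward step must keep the haloalkyne formed from 7 at low concentration and must exclude air from the phenoxide of 6.

**5 to 4.** The O–Si bond at the ester oxygen is cut. This returns the diene to a silyl enol ether with one acidic CH2 group left. The forward step needs clean deprotonation at C4 and strict exclusion of water.

**4 to 3.** The O–Si bond at the ketone oxygen is cut, which leads to a beta-keto ester. The forward step needs enolization between the two carbonyl groups and O-silylation under mild base.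

**3 to 1 and 2.** The bond between the ring-A oxygen and the CH2 group is cut. The ring-A ether is then made by plain O-alkylation with a primary chloride. The forward step needs O-alkylation rather than C-alkylation of an ambident phenoxide.

## Other disconnections considered

Alternative 1: The cut goes through both C–O bonds of ring B at C1 and C6, back to 3,5-dimethoxybenzyne A2 and its precursor 2-iodo-3,5-dimethoxyphenyl 4-chlorobenzenesulfonate A1. Forward, A1 would be made from 1 by iodination next to the hydroxyl and sulfonylation. In the key step iPrMgCl would exchange the iodine of A1, and the arylmagnesium would expel the sulfonate to give aryne A2. The chloromagnesium phenoxide of 6 should add to A2 at the aryne carbon remote from the neighbouring methoxy group, which is C6 of ring B. The arylmagnesium left at C1 would be trapped with B(OMe)3 and oxidized with H2O2 to 2,4-dimethoxy-6-(2,4,6-trimethoxyphenoxy)phenol A3. O-Arylation of A3 with a ring-A aryl bromide would give 2-(3,5-dimethoxyphenoxy)-1,5-dimethoxy-3-(2,4,6-trimethoxyphenoxy)benzene A4, and the seven methyl ethers of A4 would then be cleaved. In its favour, all three rings are bought, and the orientation of the addition to A2 rests on the well-understood inductive effect of the adjacent methoxy group. The sequence is about five steps, so on step count this alternative is the better. Against it, a magnesium phenoxide flanked by two methoxy groups is a weak nucleophile toward A2, so iPrMgCl or the arylmagnesium derived from A1 may add first. The second ether must be made by copper coupling at the oxygen of A3, which is flanked by OMe and OAr; this is the hindered coupling that the chosen plan avoids. Iodination of 1 may also go to C4, and seven ethers must be cleaved instead of five. In comparison, the chosen plan makes both hindered C–O bonds at unhindered sp3 or sp carbon and cleaves fewer ethers. It pays with three more steps and with moisture-sensitive silyl and ynol ether intermediates that Alternative 1 does not need.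

Alternative 2: The cut is at C1–C2 and C3–C4 of ring B, back to 3-(2,4,6-trimethoxyphenoxy)cyclobut-3-ene-1,2-dione A5. Forward, 1-ethoxyvinyllithium A6 would add to the ketone carbonyl of A5 that lies next to the aryloxy-bearing carbon, giving the racemic carbinol 4-(1-ethoxyethenyl)-4-hydroxy-3-(2,4,6-trimethoxyphenoxy)cyclobut-2-en-1-one A7. Heating A7 would open the four-membered ring to a vinylketene, which would close by 6-pi electrocyclization and enolize to 2-ethoxy-6-(2,4,6-trimethoxyphenoxy)benzene-1,4-diol A8. In its favour, the ring closure is intramolecular, so the substitution pattern of A8 follows from connectivity alone. On regiochemical certainty this alternative is the better, since the chosen cycloaddition depends on electronic matching of two components. The thermal ring expansion (Moore rearrangement) also needs no reagent. Against it, A8 holds only the ring-C ether. Ring A must be attached at the hydroxyl flanked by OEt and OAr after the unhindered para hydroxyl has been masked, so the hindered coupling returns together with an extra protection step. The aryloxy group of A5 sits on a vinylogous ester carbon and could be displaced by A6, and A5 itself needs about three steps from a squaric acid derivative. In comparison, at roughly seven steps the step count is about equal to that of the chosen plan. Mechanistically the ring formation is at least as secure, but structurally it solves only one of the two ether bonds.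

Alternative 3: The cut is at C2–C3 of ring B, back to a pyrone built from 4-hydroxy-6-methyl-2H-pyran-2-one A9. Forward, Mg(OMe)2 in hot methanol would open 3-(3,5-dimethoxyphenoxy)-6-methyl-4-(2,4,6-trimethoxyphenoxy)-2H-pyran-2-one A10 at the lactone carbonyl. The methyl ketone enolate of the open keto ester would then attack the ester carbon to give 4-(3,5-dimethoxyphenoxy)-5-(2,4,6-trimethoxyphenoxy)benzene-1,3-diol A11, which is the same substance as 16. In its favour, A11 needs no ester removal, so this alternative reaches 16 without a decarboxylation and is the better on that point. Both aryloxy groups are placed by connectivity, and A9 is a cheap six-carbon building block. Against it, the preparation of A10 is the weak part. C3 of A9 is nucleophilic, so an aryloxy group there needs polarity reversal through a halide or iodonium species, and the hindered phenoxide of 6 must displace a leaving group at C4. In the key step methoxide can attack C4 of A10 and expel the aryloxide, the open form can reclose to the pyrone, and the Claisen closure needs the less acidic methyl side of the ketone to attack a deactivated, enol-ether-conjugated ester. In comparison, the sequence is about six steps on paper, which is shorter than the chosen plan. Its key step is less secure mechanistically than a cycloaddition between a matched donor diene and an acceptor alkyne, and A10 is harder to reach than 5 and 12.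

Key step: step 6

Remark on the chemistry: 6 is taken as a purchasable, air-sensitive phenol and is handled under argon.
Remark on the chemistry: 4 and 5 are drawn as single geometric isomers, but any mixture of double-bond isomers is used as such, since all their sp2 carbons end up in aromatic ring B.

## Route

Step 1
Reactants: 1 3,5-dimethoxyphenol; 2 methyl 4-chloro-3-oxobutanoate
Product: 3 methyl 4-(3,5-dimethoxyphenoxy)-3-oxobutanoate
Conditions: NaH (2.2 equiv), THF, 0 °C to rt; then 1 M HCl
Reagents that add atoms: none
Why: Williamson ether synthesis; one equivalent of NaH holds the keto ester as its enolate, which suppresses self-condensation, and the sodium phenoxide of 1 displaces the primary chloride through oxygen in the aprotic solvent.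

Step 2
Reactants: 3 methyl 4-(3,5-dimethoxyphenoxy)-3-oxobutanoate
Product: 4 methyl (2Z)-4-(3,5-dimethoxyphenoxy)-3-(trimethylsilyloxy)but-2-enoate
Conditions: Me3SiCl, Et3N, toluene, rt; filtration under argon
Reagents that add atoms: chlorotrimethylsilane, C[Si](C)(C)Cl
Why: O-silylation of the conjugated enol of a beta-keto ester, which forms toward C2 between the two carbonyl groups; the double-bond geometry is of no consequence because this bond becomes the single bond of the diene.

Step 3
Reactants: 4 methyl (2Z)-4-(3,5-dimethoxyphenoxy)-3-(trimethylsilyloxy)but-2-enoate
Product: 5 (1E,3Z)-4-(3,5-dimethoxyphenoxy)-1-methoxy-1,3-bis(trimethylsilyloxy)buta-1,3-diene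
Conditions: LiN(iPr)2, THF, −78 °C; Me3SiCl, −78 °C to rt; hexane, filtration under argon, used crude
Reagents that add atoms: chlorotrimethylsilane, C[Si](C)(C)Cl
Why: Kinetic deprotonation at C4, the only acidic sp3 position left, gives the extended ester dienolate, which is silylated on the ester oxygen (standard two-stage preparation of 1-alkoxy-1,3-bis(silyloxy)butadienes, known for 4-aryloxy members).

Step 4
Reactants: 6 2,4,6-trimethoxyphenol; 7 1,1,2-trichloroethene
Product: 8 2-{[(E)-1,2-dichloroethenyl]oxy}-1,3,5-trimethoxybenzene
Conditions: K2CO3, DMF, 70 °C, argon
Reagents that add atoms: none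
Why: The base removes HCl from 7 and the potassium phenoxide of 6 adds anti to the resulting haloalkyne, which is consumed as it forms, so protonation gives the E-configured dichlorovinyl ether (first stage of the trichloroethylene route to ynol ethers); attack through oxygen on a linear two-carbon electrophile tolerates the two ortho methoxy groups.

Step 5
Reactants: 8 2-{[(E)-1,2-dichloroethenyl]oxy}-1,3,5-trimethoxybenzene; 9 di-tert-butyl dicarbonate
Product: 12 tert-butyl 3-(2,4,6-trimethoxyphenoxy)prop-2-ynoate, via chloroalkynyl ether 10 (not isolated), via lithium aryloxyacetylide 11 (not isolated)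
Conditions: n-BuLi (2.1 equiv), THF, −78 to −40 °C; 9, −78 to 0 °C; H2O; chromatography on Et3N-deactivated silica
Reagents that add atoms: none
Why: n-BuLi removes the vinylic hydrogen and LiCl is lost to give 10, a second equivalent exchanges chlorine for lithium to give 11, and acylation of this acetylide by the dicarbonate gives the ynoate; the tert-butyl ester is too hindered to be attacked again by 11 or by residual n-BuLi.

Step 6
Reactants: 5 (1E,3Z)-4-(3,5-dimethoxyphenoxy)-1-methoxy-1,3-bis(trimethylsilyloxy)buta-1,3-diene; 12 tert-butyl 3-(2,4,6-trimethoxyphenoxy)prop-2-ynoate
Product: 14 tert-butyl 3-(3,5-dimethoxyphenoxy)-4,6-dihydroxy-2-(2,4,6-trimethoxyphenoxy)benzoate, via monosilyl ether 13 (not isolated)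
Conditions: 5 (2 equiv), toluene (1 M), 90 °C, sealed tube, argon; then 10% aq. citric acid, THF, rt
Reagents that add atoms: none
Why: Diels–Alder cycloaddition–aromatization: C4 of 5, which receives electron density from three oxygens, attacks the aryloxy-bearing beta-carbon of 12 (the only acceptor position of a push–pull alkynoate) and the ester-bearing alpha-carbon bonds to the ketene-acetal carbon C1 of 5, so that C1–C6 and C4–C5 of ring B are formed. The two bonds may form in one asynchronous [4+2] event from the s-cis diene, whose aryloxy group points outward, or in sequence as a vinylogous Mukaiyama–Michael addition followed by a 6-exo-trig Claisen-type acylation of the resulting allenoate; either way ring B is the only ring closed and it closes as a six-membered carbocycle. The C(OMe)(OSiMe3) carbon then collapses with loss of methoxytrimethylsilane and the dienone enolizes to silyl ether 13, which the acidic work-up hydrolyses to 14. The closest known reaction type is the cycloaddition–aromatization of 1-alkoxy-1,3-bis(silyloxy)buta-1,3-dienes, 4-aryloxy members included, with alkynoates to give 2,4-dihydroxybenzoates; 12 differs from the usual partners only by the aryloxy substituent on its beta-carbon. No stereocenter is created. One orientation is needed and the substrates secure it: the reverse orientation would require C4 of 5 to bond to the alpha-carbon of 12, which has no acceptor character, and would mismatch the largest frontier-orbital coefficients. Because the aryloxy donor lowers the dienophilicity of 12, excess 5, high concentration and heat are used, and no Lewis acid is added since it would ionize the ynol ether and the tert-butyl ester.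

Step 7
Reactants: 14 tert-butyl 3-(3,5-dimethoxyphenoxy)-4,6-dihydroxy-2-(2,4,6-trimethoxyphenoxy)benzoate
Product: 16 4-(3,5-dimethoxyphenoxy)-5-(2,4,6-trimethoxyphenoxy)benzene-1,3-diol, via benzoic acid 15 (not isolated)
Conditions: CF3CO2H, Et3SiH (5 equiv), CH2Cl2, 0 °C to rt; evaporate; dioxane–H2O, 80 °C, argon
Reagents that add atoms: none
Why: Acidolysis of the tert-butyl ester at the alkyl–oxygen bond, with the tert-butyl cation reduced by the silane before it can alkylate an electron-rich ring (Friedel–Crafts suppression); acid 15 has a hydroxyl ortho and para and an aryloxy group ortho to the carboxyl carbon, so ipso-protonation and loss of CO2 (protodecarboxylation of a phloroglucinol-type acid) should occur on warming.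

Step 8
Reactants: 16 4-(3,5-dimethoxyphenoxy)-5-(2,4,6-trimethoxyphenoxy)benzene-1,3-diol
Product: 17 triphloroethol A, 2-[2-(3,5-dihydroxyphenoxy)-3,5-dihydroxyphenoxy]benzene-1,3,5-triol
Conditions: BBr3 (12 equiv), CH2Cl2, −78 °C to rt, argon; ice-water; EtOAc extraction; reversed-phase chromatography with degassed solvents
Reagents that add atoms: none
Why: Lewis-acid cleavage of aryl methyl ethers: bromide attacks the methyl carbon of each boron-complexed ether by SN2, while the diaryl ethers offer no sp3 carbon and should survive; no stereocenter is involved.

## Compound list

1 | 3,5-dimethoxyphenol | COc1cc(O)cc(OC)c1 | starting material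
2 | methyl 4-chloro-3-oxobutanoate (methyl 4-chloroacetoacetate) | COC(=O)CC(=O)CCl | starting material
3 | methyl 4-(3,5-dimethoxyphenoxy)-3-oxobutanoate | COC(=O)CC(=O)COc1cc(OC)cc(OC)c1 | intermediate
4 | methyl (2Z)-4-(3,5-dimethoxyphenoxy)-3-(trimethylsilyloxy)but-2-enoate | COC(=O)/C=C(\O[Si](C)(C)C)COc1cc(OC)cc(OC)c1 | intermediate
5 | (1E,3Z)-4-(3,5-dimethoxyphenoxy)-1-methoxy-1,3-bis(trimethylsilyloxy)buta-1,3-diene | CO/C(O[Si](C)(C)C)=C\C(O[Si](C)(C)C)=C\Oc1cc(OC)cc(OC)c1 | intermediate
6 | 2,4,6-trimethoxyphenol | COc1cc(OC)c(O)c(OC)c1 | starting material
7 | 1,1,2-trichloroethene (trichloroethylene) | ClC=C(Cl)Cl | starting material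
8 | 2-{[(E)-1,2-dichloroethenyl]oxy}-1,3,5-trimethoxybenzene | COc1cc(OC)c(O/C(Cl)=C\Cl)c(OC)c1 | intermediate
9 | di-tert-butyl dicarbonate | CC(C)(C)OC(=O)OC(=O)OC(C)(C)C | starting material
10 | 2-[(chloroethynyl)oxy]-1,3,5-trimethoxybenzene | COc1cc(OC)c(OC#CCl)c(OC)c1 | intermediate
11 | lithium 2-(2,4,6-trimethoxyphenoxy)ethynide | [Li]C#COc1c(OC)cc(OC)cc1OC | intermediate
12 | tert-butyl 3-(2,4,6-trimethoxyphenoxy)prop-2-ynoate | CC(C)(C)OC(=O)C#COc1c(OC)cc(OC)cc1OC | intermediate
13 | tert-butyl 3-(3,5-dimethoxyphenoxy)-6-hydroxy-2-(2,4,6-trimethoxyphenoxy)-4-(trimethylsilyloxy)benzoate | CC(C)(C)OC(=O)c1c(O)cc(O[Si](C)(C)C)c(Oc2cc(OC)cc(OC)c2)c1Oc1c(OC)cc(OC)cc1OC | intermediate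
14 | tert-butyl 3-(3,5-dimethoxyphenoxy)-4,6-dihydroxy-2-(2,4,6-trimethoxyphenoxy)benzoate | CC(C)(C)OC(=O)c1c(O)cc(O)c(Oc2cc(OC)cc(OC)c2)c1Oc1c(OC)cc(OC)cc1OC | intermediate
15 | 3-(3,5-dimethoxyphenoxy)-4,6-dihydroxy-2-(2,4,6-trimethoxyphenoxy)benzoic acid | OC(=O)c1c(O)cc(O)c(Oc2cc(OC)cc(OC)c2)c1Oc1c(OC)cc(OC)cc1OC | intermediate
16 | 4-(3,5-dimethoxyphenoxy)-5-(2,4,6-trimethoxyphenoxy)benzene-1,3-diol | Oc1cc(O)c(Oc2cc(OC)cc(OC)c2)c(Oc2c(OC)cc(OC)cc2OC)c1 | intermediate
17 | triphloroethol A, 2-[2-(3,5-dihydroxyphenoxy)-3,5-dihydroxyphenoxy]benzene-1,3,5-triol | Oc1cc(O)cc(Oc2c(O)cc(O)cc2Oc2c(O)cc(O)cc2O)c1 | target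

## Step count and risk

Total step count: 8. Longest linear sequence: 6 (steps 1, 2, 3, 6, 7, 8); steps 4 and 5 form the second branch.

**Step 6 (key step).** The most likely failure is that the cycloaddition is too slow at the doubly oxygenated, hindered alkyne carbon. The diene would then decompose by silyl migration or hydrolysis, or the reaction would stop after the first C–C bond and give an open-chain adduct on work-up. Fallback (sets out from 6, returns at 17): nucleophilic aromatic substitution of purchasable 2-fluoro-4,6-dimethoxybenzaldehyde by the caesium salt of 6 (Cs2CO3, DMSO, 110 °C) should give 2,4-dimethoxy-6-(2,4,6-trimethoxyphenoxy)benzaldehyde F1, since the leaving group is ortho to the aldehyde and meta to both methoxy groups. Baeyer–Villiger oxidation of F1 (mCPBA, NaHCO3, CH2Cl2, 0 °C) would give 2,4-dimethoxy-6-(2,4,6-trimethoxyphenoxy)phenyl formate F2, and methanolysis of F2 (K2CO3, MeOH) would give 2,4-dimethoxy-6-(2,4,6-trimethoxyphenoxy)phenol F3, the same substance as A3. Ullmann-type O-arylation of F3 with 1-bromo-3,5-dimethoxybenzene (CuI, picolinic acid, K3PO4, DMSO, 100 °C) would give 2-(3,5-dimethoxyphenoxy)-1,5-dimethoxy-3-(2,4,6-trimethoxyphenoxy)benzene F4, the same substance as A4. BBr3 would then cleave the seven methyl ethers of F4 to 17. This gives up the ring synthesis and accepts one hindered copper coupling in exchange for well-established reaction types.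

**Step 5.** Formation of 11 needs an excess of n-BuLi that is still present when 9 is added. The likely failures are competing lithiation of ring C between two methoxy groups, consumption of 9 by surplus butyllithium, and hydration of the electron-rich triple bond during isolation. Fallback (sets out from 8, returns at 12): the acetylide 11 is quenched with methanol at −78 °C and 2-(ethynyloxy)-1,3,5-trimethoxybenzene F5 is isolated by filtration through basic alumina. F5 is then metalated with LiN(SiMe3)2 (THF, −78 °C), a base that does not lithiate the ring or attack the dicarbonate, and the acetylide is acylated with 9 to give 12.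

**Step 8.** The likely failures are incomplete cleavage of the five ethers, because partly cleaved boron complexes precipitate, and oxidative loss of the polar heptaphenol during aqueous isolation and chromatography. Fallback (sets out from 16, returns at 17): the crude product of the BBr3 reaction is not purified but acetylated (Ac2O, pyridine) to triphloroethol A heptaacetate F6. F6 is a neutral compound from which partly methylated material can be separated on silica. Acid-catalysed methanolysis of F6 (HCl in MeOH, rt, argon) would release 17 with methyl acetate as the only by-product, so evaporation suffices and no phenolate is ever formed.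

**Step 1.** The likely failures are C-alkylation of the ambident phenoxide of 1 at a ring carbon between two oxygens and self-condensation of the enolate of 2. Fallback (sets out from 1, returns at 3): O-alkylation of 1 with sodium chloroacetate in aqueous NaOH would give 2-(3,5-dimethoxyphenoxy)acetic acid F7. Activation of F7 with carbonyldiimidazole and C-acylation of Meldrum's acid would give 5-[2-(3,5-dimethoxyphenoxy)-1-hydroxyethylidene]-2,2-dimethyl-1,3-dioxane-4,6-dione F8. Heating F8 in methanol would open the dioxanedione with loss of acetone and CO2 to give 3.

## Further compounds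

F1 | step 6 | 2,4-dimethoxy-6-(2,4,6-trimethoxyphenoxy)benzaldehyde | O=Cc1c(OC)cc(OC)cc1Oc1c(OC)cc(OC)cc1OC
F2 | step 6 | 2,4-dimethoxy-6-(2,4,6-trimethoxyphenoxy)phenyl formate | O=COc1c(OC)cc(OC)cc1Oc1c(OC)cc(OC)cc1OC
F3 | step 6 | 2,4-dimethoxy-6-(2,4,6-trimethoxyphenoxy)phenol | Oc1c(OC)cc(OC)cc1Oc1c(OC)cc(OC)cc1OC
F4 | step 6 | 2-(3,5-dimethoxyphenoxy)-1,5-dimethoxy-3-(2,4,6-trimethoxyphenoxy)benzene | COc1cc(OC)cc(Oc2c(OC)cc(OC)cc2Oc2c(OC)cc(OC)cc2OC)c1
F5 | step 5 | 2-(ethynyloxy)-1,3,5-trimethoxybenzene | C#COc1c(OC)cc(OC)cc1OC
F6 | step 8 | triphloroethol A heptaacetate, 2-[2-(3,5-diacetoxyphenoxy)-3,5-diacetoxyphenoxy]benzene-1,3,5-triyl triacetate | CC(=O)Oc1cc(OC(C)=O)cc(Oc2c(OC(C)=O)cc(OC(C)=O)cc2Oc2c(OC(C)=O)cc(OC(C)=O)cc2OC(C)=O)c1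
F7 | step 1 | 2-(3,5-dimethoxyphenoxy)acetic acid | COc1cc(OCC(O)=O)cc(OC)c1
F8 | step 1 | 5-[2-(3,5-dimethoxyphenoxy)-1-hydroxyethylidene]-2,2-dimethyl-1,3-dioxane-4,6-dione | COc1cc(OCC(O)=C2C(=O)OC(C)(C)OC2=O)cc(OC)c1
A1 | alternative 1 | 2-iodo-3,5-dimethoxyphenyl 4-chlorobenzenesulfonate | COc1cc(OC)c(I)c(OS(=O)(=O)c2ccc(Cl)cc2)c1
A2 | alternative 1 | 3,5-dimethoxybenzyne (1,2-didehydro-3,5-dimethoxybenzene) | COC1=CC(OC)=CC#C1
A3 | alternative 1 | 2,4-dimethoxy-6-(2,4,6-trimethoxyphenoxy)phenol | Oc1c(OC)cc(OC)cc1Oc1c(OC)cc(OC)cc1OC
A4 | alternative 1 | 2-(3,5-dimethoxyphenoxy)-1,5-dimethoxy-3-(2,4,6-trimethoxyphenoxy)benzene | COc1cc(OC)cc(Oc2c(OC)cc(OC)cc2Oc2c(OC)cc(OC)cc2OC)c1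
A5 | alternative 2 | 3-(2,4,6-trimethoxyphenoxy)cyclobut-3-ene-1,2-dione | COc1cc(OC)c(OC2=CC(=O)C2=O)c(OC)c1
A6 | alternative 2 | 1-ethoxyvinyllithium | [Li]C(=C)OCC
A7 | alternative 2 | 4-(1-ethoxyethenyl)-4-hydroxy-3-(2,4,6-trimethoxyphenoxy)cyclobut-2-en-1-one (racemic) | CCOC(=C)C1(O)C(Oc2c(OC)cc(OC)cc2OC)=CC1=O
A8 | alternative 2 | 2-ethoxy-6-(2,4,6-trimethoxyphenoxy)benzene-1,4-diol | CCOc1cc(O)cc(Oc2c(OC)cc(OC)cc2OC)c1O
A9 | alternative 3 | 4-hydroxy-6-methyl-2H-pyran-2-one | Cc1cc(O)cc(=O)o1
A10 | alternative 3 | 3-(3,5-dimethoxyphenoxy)-6-methyl-4-(2,4,6-trimethoxyphenoxy)-2H-pyran-2-one | Cc1cc(Oc2c(OC)cc(OC)cc2OC)c(Oc2cc(OC)cc(OC)c2)c(=O)o1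
A11 | alternative 3 | 4-(3,5-dimethoxyphenoxy)-5-(2,4,6-trimethoxyphenoxy)benzene-1,3-diol | Oc1cc(O)c(Oc2cc(OC)cc(OC)c2)c(Oc2c(OC)cc(OC)cc2OC)c1
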